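**Plan**

1. The polyene is cut at C11=C12 and C11'=C12' (two Wittig reactions, C15 + C10 + C15). The 5',6'-seco-5',6'-dione end is traced back, by reconnecting C5'–C6', to a second copy of the 3,5,6-trihydroxy ring, so one C15 phosphonium salt serves both ends.
2. In the ring the trans C5/C6 diol goes back to a syn 5,6-epoxide and then to a C5=C6 olefin. The cyclohexene is cut at C4–C5 and C1–C6 into a 2-silyloxy diene and an ynoate.
3. Enabling feature: ring atoms C1(Me2)–C2–C3(O)–C4 carry the pattern of mesityl oxide and C5(Me)–C6–C7 that of a but-2-ynoate, with the C3 oxygen para to C6, which is the orientation a 2-oxygenated diene gives with an acetylenic ester.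
4. Forward: the carbocycle is closed first (step 2, achiral) and elaborated C10 → C13 → C15. Part of the C15 salt is myristoylated, joined to the C10 dialdehyde and ring-opened by glycol cleavage to give the seco end; the last Wittig joins the halves.
5. Stereochemistry: C3 and C3' from one enzymatic ketone reduction; C5 and C6 from hydroxyl-directed syn epoxidation followed by inverting attack of water at C5; E double bonds from HWE/Wittig reactions with thermal Z→E equilibration.

Key step: step 2

Remark: carotenoid locants are used (ring: C1 = CMe2, C3 = CHOH, C5 = C(OH)Me, C6 = C(OH) bearing the chain; primed locants for the seco end). C3 and C3' have the same spatial arrangement, so one enantiomer of the C15 unit serves both ends.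
Assumption: an (R)-selective ketoreductase that accepts ketone 5 is available from commercial enzyme panels.

**Route**

Step 1
Reactants: 1 mesityl oxide (4-methylpent-3-en-2-one)
Product: 2 2-(tert-butyldimethylsilyloxy)-4-methylpenta-1,3-diene
Conditions: TBSOTf, Et3N, Et2O, 0 °C
Reagents that add atoms: tert-butyldimethylsilyl triflate, CC(C)(C)[Si](C)(C)OS(=O)(=O)C(F)(F)F
Why: Silyl dienol ether formation by soft enolisation: O-silylation followed by kinetic deprotonation of the α'-methyl group should give the cross-conjugated 2-silyloxy diene.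

Step 2
Reactants: 2 2-(tert-butyldimethylsilyloxy)-4-methylpenta-1,3-diene; 3 ethyl but-2-ynoate
Product: 5 ethyl 2,6,6-trimethyl-4-oxocyclohex-1-ene-1-carboxylate, via silyl enol ether cycloadduct 4 (not isolated)
Conditions: AlBr3/AlMe3 (10:1, 0.2 equiv), toluene–CH2Cl2, −10 °C → rt; then 1 M HCl, THF, 0 °C
Reagents that add atoms: none
Why: Lewis-acid-promoted normal-demand Diels–Alder reaction of an electron-rich 2-silyloxy diene with an acetylenic ester: the ester-bound aluminium Lewis acid lowers the ynoate LUMO, diene C4 (largest HOMO coefficient) bonds to the ynoate β-carbon C5 and the gem-dimethyl terminus C1 to the α-carbon C6, so both ring bonds C4–C5 and C1–C6 form in one operation, concertedly but asynchronously (in the stepwise limit a Mukaiyama–Michael addition followed by Michael closure of the allenoate onto the unveiled enone gives the same product). The closest known reaction type is the Lewis-acid-catalysed cycloaddition of hindered 2-silyloxy-1,3-dienes carrying a disubstituted terminus with enones, and of simple 2-silyloxy dienes with propiolates and butynoates. The ring closes in the [4π+2π] mode with an alkyne as the 2π partner, so a cyclohexa-1,4-diene results and no stereocentre is created; the enol ether marks C3 for the later carbinol and the tetrasubstituted C5=C6 bond is the handle for the trans-diol. The selectivity needed is regiochemical (C3 oxygen para to the ester-bearing C6) and is secured by the two donors of the diene acting in concert, since the 2-silyloxy group directs para and the disubstituted terminus directs ortho, both to the same orientation. The Z-methyl of the diene disfavours the s-cis conformer, which is why a strong mixed Lewis acid is used and not heat. Brief cold aqueous acid then hydrolyses the silyl enol ether to the β,γ-unsaturated ketone under conditions mild enough to leave the C5=C6 bond in place.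

Step 3
Reactants: 5 ethyl 2,6,6-trimethyl-4-oxocyclohex-1-ene-1-carboxylate
Product: 6 ethyl (4R)-4-hydroxy-2,6,6-trimethylcyclohex-1-ene-1-carboxylate
Conditions: (R)-selective ketoreductase (Lactobacillus kefir ADH type), NADP+ (cat.), i-PrOH, phosphate buffer pH 7, 30 °C
Reagents that add atoms: none
Why: Enzymatic asymmetric ketone reduction: the enzyme should distinguish the CMe2-flanked methylene from the allylic methylene, as reductases do for the closely related 2,2,6-trimethylcyclohexane-1,4-dione, and set C3 in the (R) sense (the arrangement that is named 3S after 5,6-oxygenation), while the neutral buffer avoids migration of the β,γ-double bond.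

Step 4
Reactants: 6 ethyl (4R)-4-hydroxy-2,6,6-trimethylcyclohex-1-ene-1-carboxylate
Product: 7 (1R)-4-(hydroxymethyl)-3,5,5-trimethylcyclohex-3-en-1-ol
Conditions: LiAlH4, THF, 0 °C
Reagents that add atoms: none
Why: Hydride reduction of the hindered, twisted conjugated ester should proceed 1,2 to the allylic alcohol without touching the tetrasubstituted olefin or C3.

Step 5
Reactants: 7 (1R)-4-(hydroxymethyl)-3,5,5-trimethylcyclohex-3-en-1-ol
Product: 8 (1S,3S,6S)-6-(hydroxymethyl)-1,5,5-trimethyl-7-oxabicyclo[4.1.0]heptan-3-ol (epoxide cis to the ring hydroxyl)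
Conditions: VO(acac)2 (cat.), t-BuOOH, toluene, rt
Reagents that add atoms: tert-butyl hydroperoxide, CC(C)(C)OO
Why: Hydroxyl-directed vanadium-catalysed epoxidation: the vanadium-bound homoallylic ring alkoxide (with the facially neutral allylic CH2O group) should deliver oxygen to the face of the C5=C6 bond cis to the C3 hydroxyl, setting C5 and C6 as the syn epoxide.

Step 6
Reactants: 8 (1S,3S,6S)-6-(hydroxymethyl)-1,5,5-trimethyl-7-oxabicyclo[4.1.0]heptan-3-ol
Product: 9 (1R,4S,6S)-4-hydroxy-2,2,6-trimethyl-7-oxabicyclo[4.1.0]heptane-1-carbaldehyde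
Conditions: TEMPO (cat.), PhI(OAc)2, CH2Cl2, rt
Reagents that add atoms: none
Why: Oxoammonium (TEMPO) oxidation is selective for the primary alcohol and should give the non-enolisable epoxy aldehyde while leaving the secondary hydroxyl and the epoxide intact.

Step 7
Reactants: 9 (1R,4S,6S)-4-hydroxy-2,2,6-trimethyl-7-oxabicyclo[4.1.0]heptane-1-carbaldehyde; 10 diethyl (2-oxopropyl)phosphonate
Product: 11 (3E)-4-[(1R,4S,6S)-4-hydroxy-2,2,6-trimethyl-7-oxabicyclo[4.1.0]heptan-1-yl]but-3-en-2-one
Conditions: LiCl, i-Pr2NEt, MeCN, rt → 40 °C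
Reagents that add atoms: none
Why: Horner–Wadsworth–Emmons olefination of the aldehyde with a β-ketophosphonate under mild LiCl/amine conditions should give the E-enone (C7=C8) without opening the epoxide or requiring protection of the hydroxyl.

Step 8
Reactants: 11 (3E)-4-[(1R,4S,6S)-4-hydroxy-2,2,6-trimethyl-7-oxabicyclo[4.1.0]heptan-1-yl]but-3-en-2-one
Product: 12 (3E)-4-[(1R,2R,4S)-1,2,4-trihydroxy-2,6,6-trimethylcyclohexyl]but-3-en-2-one
Conditions: HClO4 (0.1 M aq.), THF, 0 °C → rt
Reagents that add atoms: water, O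
Why: Acid-catalysed anti hydrolysis of the epoxide: water should attack C5 with inversion, because cleavage at C6 would place positive charge next to the electron-poor enone and because axial attack at C5 is the trans-diaxial opening mode with the C3 hydroxyl equatorial, giving the 5R,6R trans-diol; the cis-disposed C3 hydroxyl cannot intercept either carbon.

Step 9
Reactants: 12 (3E)-4-[(1R,2R,4S)-1,2,4-trihydroxy-2,6,6-trimethylcyclohexyl]but-3-en-2-one; 13 triethyl phosphonoacetate
Product: 14 ethyl (2E,4E)-3-methyl-5-[(1R,2R,4S)-1,2,4-trihydroxy-2,6,6-trimethylcyclohexyl]penta-2,4-dienoate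
Conditions: 13 (4 equiv), NaH (4 equiv), THF, 0 → 50 °C
Reagents that add atoms: none
Why: Horner–Wadsworth–Emmons olefination of the unhindered methyl ketone with excess stabilised phosphonate anion should give mainly the 2E dienoate (C9=C10), the minor 2Z isomer being removable by chromatography, and the free hydroxyls are tolerated as alkoxides.

Step 10
Reactants: 14 ethyl (2E,4E)-3-methyl-5-[(1R,2R,4S)-1,2,4-trihydroxy-2,6,6-trimethylcyclohexyl]penta-2,4-dienoate
Product: 15 (1R,2R,4S)-1-[(1E,3E)-5-hydroxy-3-methylpenta-1,3-dien-1-yl]-2,6,6-trimethylcyclohexane-1,2,4-triol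
Conditions: i-Bu2AlH (excess), CH2Cl2–THF, −78 → 0 °C
Reagents that add atoms: none
Why: Aluminium hydride 1,2-reduction of the dienoate should give the primary allylic alcohol with retention of both double-bond geometries.

Step 11
Reactants: 15 (1R,2R,4S)-1-[(1E,3E)-5-hydroxy-3-methylpenta-1,3-dien-1-yl]-2,6,6-trimethylcyclohexane-1,2,4-triol
Product: 17 [(2E,4E)-3-methyl-5-[(1R,2R,4S)-1,2,4-trihydroxy-2,6,6-trimethylcyclohexyl]penta-2,4-dien-1-yl]triphenylphosphonium bromide, via allylic bromide 16 (not isolated)
Conditions: CBr4, PPh3, CH2Cl2, −30 °C; then PPh3, EtOAc, rt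
Reagents that add atoms: carbon tetrabromide, BrC(Br)(Br)Br; triphenylphosphine, c1ccc(cc1)P(c1ccccc1)c1ccccc1
Why: Appel bromination should take the primary allylic hydroxyl much faster than the secondary or tertiary ones at low temperature, and SN2 quaternisation by PPh3 then gives the phosphonium salt under acid-free conditions that do not ionise the tertiary allylic C6 hydroxyl.

Step 12
Reactants: 17 [(2E,4E)-3-methyl-5-[(1R,2R,4S)-1,2,4-trihydroxy-2,6,6-trimethylcyclohexyl]penta-2,4-dien-1-yl]triphenylphosphonium bromide; 18 tetradecanoyl chloride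
Product: 19 [(2E,4E)-5-[(1R,2R,4S)-1,2-dihydroxy-2,6,6-trimethyl-4-(tetradecanoyloxy)cyclohexyl]-3-methylpenta-2,4-dien-1-yl]triphenylphosphonium bromide
Conditions: pyridine, DMAP (cat.), CH2Cl2, 0 °C → rt
Reagents that add atoms: none
Why: DMAP-catalysed O-acylation should occur only at the single secondary hydroxyl, since the two tertiary hydroxyls are too hindered and pyridine is too weak a base to form the ylide.

Step 13
Reactants: 19 [(2E,4E)-5-[(1R,2R,4S)-1,2-dihydroxy-2,6,6-trimethyl-4-(tetradecanoyloxy)cyclohexyl]-3-methylpenta-2,4-dien-1-yl]triphenylphosphonium bromide; 20 (2E,4E,6E)-2,7-dimethylocta-2,4,6-trienedial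
Product: 21 (2E,4E,6E,8E,10E,12E)-13-[(1R,2R,4S)-1,2-dihydroxy-2,6,6-trimethyl-4-(tetradecanoyloxy)cyclohexyl]-2,7,11-trimethyltrideca-2,4,6,8,10,12-hexaenal
Conditions: 20 (3 equiv), 1,2-epoxybutane, EtOH, 65 °C; then n-heptane, 80 °C (Z→E)
Reagents that add atoms: none
Why: Wittig olefination under epoxide-buffered, nearly neutral conditions (the epoxide scavenges HBr and releases the ylide) should spare the myristate; excess dialdehyde favours mono-olefination and warming equilibrates the new disubstituted double bond to E.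

Step 14
Reactants: 21 (2E,4E,6E,8E,10E,12E)-13-[(1R,2R,4S)-1,2-dihydroxy-2,6,6-trimethyl-4-(tetradecanoyloxy)cyclohexyl]-2,7,11-trimethyltrideca-2,4,6,8,10,12-hexaenal
Product: 22 (2E,4E,6E,8E,10E,12E,17S)-2,7,11,15,15-pentamethyl-1,14,19-trioxoicosa-2,4,6,8,10,12-hexaen-17-yl tetradecanoate
Conditions: Pb(OAc)4, CH2Cl2, 0 °C → rt
Reagents that add atoms: none
Why: Criegee glycol cleavage: Pb(OAc)4 cleaves ditertiary trans-diaxial 1,2-diols that cannot form a cyclic periodate ester, so the C5'–C6' bond should break to give the methyl ketone and the polyene-conjugated ketone of the seco end, mirroring its presumed biogenesis and leaving C3' untouched.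

Step 15
Reactants: 22 (2E,4E,6E,8E,10E,12E,17S)-2,7,11,15,15-pentamethyl-1,14,19-trioxoicosa-2,4,6,8,10,12-hexaen-17-yl tetradecanoate; 17 [(2E,4E)-3-methyl-5-[(1R,2R,4S)-1,2,4-trihydroxy-2,6,6-trimethylcyclohexyl]penta-2,4-dien-1-yl]triphenylphosphonium bromide
Product: 23 (all-E)-(3S,5R,6R,3'S)-3,5,6-trihydroxy-3'-(tetradecanoyloxy)-5,6-dihydro-5',6'-seco-β,β-carotene-5',6'-dione (target)
Conditions: 1,2-epoxybutane, EtOH–CH2Cl2, 60 °C; then n-heptane, 70 °C (Z→E)
Reagents that add atoms: none
Why: Wittig olefination of the aldehyde (far more reactive than the two ketones) by the semi-stabilised ylide of the unprotected triol salt under nearly neutral conditions should form C11=C12 without β-elimination of the myristate, and warming equilibrates the new bond to E.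

**Compound list**

1 | mesityl oxide (4-methylpent-3-en-2-one) | CC(=O)C=C(C)C | starting material
2 | 2-(tert-butyldimethylsilyloxy)-4-methylpenta-1,3-diene | C=C(O[Si](C)(C)C(C)(C)C)C=C(C)C | intermediate
3 | ethyl but-2-ynoate | CCOC(=O)C#CC | starting material
4 | ethyl 4-(tert-butyldimethylsilyloxy)-2,6,6-trimethylcyclohexa-1,4-diene-1-carboxylate | CCOC(=O)C1=C(C)CC(O[Si](C)(C)C(C)(C)C)=CC1(C)C | intermediate
5 | ethyl 2,6,6-trimethyl-4-oxocyclohex-1-ene-1-carboxylate | CCOC(=O)C1=C(C)CC(=O)CC1(C)C | intermediate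
6 | ethyl (4R)-4-hydroxy-2,6,6-trimethylcyclohex-1-ene-1-carboxylate | CCOC(=O)C1=C(C)C[C@@H](O)CC1(C)C | intermediate
7 | (1R)-4-(hydroxymethyl)-3,5,5-trimethylcyclohex-3-en-1-ol | OCC1=C(C)C[C@@H](O)CC1(C)C | intermediate
8 | (1S,3S,6S)-6-(hydroxymethyl)-1,5,5-trimethyl-7-oxabicyclo[4.1.0]heptan-3-ol | OC[C@]12O[C@@]1(C)C[C@@H](O)CC2(C)C | intermediate
9 | (1R,4S,6S)-4-hydroxy-2,2,6-trimethyl-7-oxabicyclo[4.1.0]heptane-1-carbaldehyde | O=C[C@]12O[C@@]1(C)C[C@@H](O)CC2(C)C | intermediate
10 | diethyl (2-oxopropyl)phosphonate | CCOP(=O)(CC(C)=O)OCC | starting material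
11 | (3E)-4-[(1R,4S,6S)-4-hydroxy-2,2,6-trimethyl-7-oxabicyclo[4.1.0]heptan-1-yl]but-3-en-2-one | CC(=O)/C=C/[C@]12O[C@@]1(C)C[C@@H](O)CC2(C)C | intermediate
12 | (3E)-4-[(1R,2R,4S)-1,2,4-trihydroxy-2,6,6-trimethylcyclohexyl]but-3-en-2-one | CC(=O)/C=C/[C@@]1(O)C(C)(C)C[C@H](O)C[C@@]1(C)O | intermediate
13 | triethyl phosphonoacetate | CCOC(=O)CP(=O)(OCC)OCC | starting material
14 | ethyl (2E,4E)-3-methyl-5-[(1R,2R,4S)-1,2,4-trihydroxy-2,6,6-trimethylcyclohexyl]penta-2,4-dienoate | CCOC(=O)/C=C(C)/C=C/[C@@]1(O)C(C)(C)C[C@H](O)C[C@@]1(C)O | intermediate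
15 | (1R,2R,4S)-1-[(1E,3E)-5-hydroxy-3-methylpenta-1,3-dien-1-yl]-2,6,6-trimethylcyclohexane-1,2,4-triol | OC/C=C(C)/C=C/[C@@]1(O)C(C)(C)C[C@H](O)C[C@@]1(C)O | intermediate
16 | (1R,2R,4S)-1-[(1E,3E)-5-bromo-3-methylpenta-1,3-dien-1-yl]-2,6,6-trimethylcyclohexane-1,2,4-triol | BrC/C=C(C)/C=C/[C@@]1(O)C(C)(C)C[C@H](O)C[C@@]1(C)O | intermediate
17 | [(2E,4E)-3-methyl-5-[(1R,2R,4S)-1,2,4-trihydroxy-2,6,6-trimethylcyclohexyl]penta-2,4-dien-1-yl]triphenylphosphonium bromide | [Br-].c1ccccc1[P+](c1ccccc1)(c1ccccc1)C/C=C(C)/C=C/[C@@]1(O)C(C)(C)C[C@H](O)C[C@@]1(C)O | intermediate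
18 | tetradecanoyl chloride (myristoyl chloride) | CCCCCCCCCCCCCC(=O)Cl | starting material
19 | [(2E,4E)-5-[(1R,2R,4S)-1,2-dihydroxy-2,6,6-trimethyl-4-(tetradecanoyloxy)cyclohexyl]-3-methylpenta-2,4-dien-1-yl]triphenylphosphonium bromide | [Br-].c1ccccc1[P+](c1ccccc1)(c1ccccc1)C/C=C(C)/C=C/[C@@]1(O)C(C)(C)C[C@H](OC(=O)CCCCCCCCCCCCC)C[C@@]1(C)O | intermediate
20 | (2E,4E,6E)-2,7-dimethylocta-2,4,6-trienedial | O=C/C(C)=C/C=C/C=C(C)/C=O | starting material
21 | (2E,4E,6E,8E,10E,12E)-13-[(1R,2R,4S)-1,2-dihydroxy-2,6,6-trimethyl-4-(tetradecanoyloxy)cyclohexyl]-2,7,11-trimethyltrideca-2,4,6,8,10,12-hexaenal | O=C/C(C)=C/C=C/C=C(C)/C=C/C=C(C)/C=C/[C@@]1(O)C(C)(C)C[C@H](OC(=O)CCCCCCCCCCCCC)C[C@@]1(C)O | intermediate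
22 | (2E,4E,6E,8E,10E,12E,17S)-2,7,11,15,15-pentamethyl-1,14,19-trioxoicosa-2,4,6,8,10,12-hexaen-17-yl tetradecanoate | CCCCCCCCCCCCCC(=O)O[C@H](CC(C)=O)CC(C)(C)C(=O)/C=C/C(C)=C/C=C/C(C)=C/C=C/C=C(C)/C=O | intermediate
23 | (all-E)-(3S,5R,6R,3'S)-3,5,6-trihydroxy-3'-(tetradecanoyloxy)-5,6-dihydro-5',6'-seco-β,β-carotene-5',6'-dione | CCCCCCCCCCCCCC(=O)O[C@H](CC(C)=O)CC(C)(C)C(=O)/C=C/C(C)=C/C=C/C(C)=C/C=C/C=C(C)/C=C/C=C(C)/C=C/[C@@]1(O)C(C)(C)C[C@H](O)C[C@@]1(C)O | target

**Totals and risks**

Total step count: 15. Longest linear sequence: 15 steps (1 → 23; salt 17 is drawn on twice, in steps 12 and 15).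

Steps most likely to fail:

Step 2. The cycloaddition may stall because the Z-methyl group of diene 2 disfavours the s-cis conformer, or the silyl enol ether may be lost by protodesilylation or oligomerisation under the Lewis acid before it reacts. Fallback: set out from 1 and condense it with ethyl acetoacetate (ZnCl2, toluene, reflux with azeotropic removal of water; Michael addition followed by aldol condensation, a Robinson-type annulation) to give racemic ethyl 2,6,6-trimethyl-4-oxocyclohex-2-ene-1-carboxylate F1. Its extended enolate (LiN(i-Pr)2, THF, −78 °C) is protonated kinetically at the α-carbon with AcOH, which moves the double bond to C5=C6 and returns to the route at 5.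

Step 3. The enzyme may discriminate poorly between the two methylene flanks of the ketone, or the β,γ-double bond may migrate into conjugation with the ketone during the slow biotransformation. Fallback: set out from 5 and reduce it under Luche conditions (NaBH4, CeCl3·7H2O, MeOH, −40 °C) to racemic ethyl 4-hydroxy-2,6,6-trimethylcyclohex-1-ene-1-carboxylate F2. Lipase-catalysed kinetic resolution (Pseudomonas fluorescens lipase, vinyl acetate, t-BuOMe) should give ethyl (4R)-4-acetoxy-2,6,6-trimethylcyclohex-1-ene-1-carboxylate F3 and leave ethyl (4S)-4-hydroxy-2,6,6-trimethylcyclohex-1-ene-1-carboxylate F4, which is separated and recycled by periodinane oxidation to 5. F3 is reduced with LiAlH4 under the conditions of step 4 (ester and acetate both cleaved) and the route is rejoined at 7. Should the lipase prefer the other enantiomer, the roles of acetate and free alcohol are exchanged.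

Step 14. Cleavage of the conformationally locked trans-diaxial ditertiary glycol may be sluggish, and during a long exposure Pb(OAc)4 may oxidise the polyene aldehyde. Fallback: move the cleavage to the short-chain stage. Set out from 19 and treat it with Pb(OAc)4 (CH2Cl2, rt, forcing conditions tolerable in the absence of a long polyene) to give [(2E,4E,9S)-3,7,7-trimethyl-6,11-dioxo-9-(tetradecanoyloxy)dodeca-2,4-dien-1-yl]triphenylphosphonium bromide F5. F5 is then condensed with an excess of 20 under the Wittig conditions of step 13 (1,2-epoxybutane, EtOH, 65 °C, then thermal Z→E equilibration), and the route is rejoined at 22.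

Further compounds
F1 | step 2 | ethyl 2,6,6-trimethyl-4-oxocyclohex-2-ene-1-carboxylate (racemic) | CCOC(=O)C1C(C)=CC(=O)CC1(C)C
F2 | step 3 | ethyl 4-hydroxy-2,6,6-trimethylcyclohex-1-ene-1-carboxylate (racemic) | CCOC(=O)C1=C(C)CC(O)CC1(C)C
F3 | step 3 | ethyl (4R)-4-acetoxy-2,6,6-trimethylcyclohex-1-ene-1-carboxylate | CCOC(=O)C1=C(C)C[C@@H](OC(C)=O)CC1(C)C
F4 | step 3 | ethyl (4S)-4-hydroxy-2,6,6-trimethylcyclohex-1-ene-1-carboxylate | CCOC(=O)C1=C(C)C[C@H](O)CC1(C)C
F5 | step 14 | [(2E,4E,9S)-3,7,7-trimethyl-6,11-dioxo-9-(tetradecanoyloxy)dodeca-2,4-dien-1-yl]triphenylphosphonium bromide | [Br-].CCCCCCCCCCCCCC(=O)O[C@H](CC(C)=O)CC(C)(C)C(=O)/C=C/C(C)=C/C[P+](c1ccccc1)(c1ccccc1)c1ccccc1
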